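**Retrosynthetic overview**
1. Target 20 ⇐ diol acetylation, C-19 alcohol→aldehyde, ester hydrolysis ⇐ ring-A work on one ketone: C-3 directed reduction, C-2 enolate hydroxylation, C-4 reductive formylation then methylation.
2. That ketone ⇐ bicyclic cross-conjugated dienone 7 (ring A still carries the phenol carbon skeleton).
3. Key step: 7 ⇐ phenol 6 by oxidative dearomatisation of the 4-methylphenol ring with closure of ring B (C-9–C-10 bond) by the tethered (E)-alkene; this sets C-9, C-10 and the ring-B alkene.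
4. 6 ⇐ 3-bromo-4-methylphenol (cheap bromocresol) + triene ester 3 (B-alkyl Suzuki–Miyaura); 3 ⇐ methyl geranate (allylic oxidation, Wittig).
5. Ring order: ring A is the purchased arene; ring B is closed onto it in the dearomatisation; C-5, C-4, C-2 and C-3 are then relayed from C-10.

Labdane numbering is used in the text: decalin C-1 to C-10, C-19 the formyl carbon on C-4, C-20 the angular methyl on C-10.

Assumption: the sense of induction of the chiral aryl-λ3-iodane in step 4 cannot be predicted from precedent; it is to be established from the dienone obtained on the first run.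

**Step 1**
Reactants: 1 methyl (2E)-3,7-dimethylocta-2,6-dienoate (methyl geranate)
Product: 2 methyl (2E,6E)-3,7-dimethyl-8-oxoocta-2,6-dienoate
Conditions: SeO2 (1.1 equiv), 1,4-dioxane, 80 °C
Reagents that add atoms: selenium dioxide, O=[Se]=O
Why: Riley allylic oxidation takes the (E)-methyl group of the electron-rich 6,7-alkene to the (E)-enal, the enoate alkene being too electron-poor to react; no stereocentre is formed.

**Step 2**
Reactants: 2 methyl (2E,6E)-3,7-dimethyl-8-oxoocta-2,6-dienoate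
Product: 3 methyl (2E,6E)-3,7-dimethylnona-2,6,8-trienoate
Conditions: Ph3PCH3Br, KOtBu, THF, 0 °C
Reagents that add atoms: methyltriphenylphosphonium bromide, C[P+](c1ccccc1)(c1ccccc1)c1ccccc1.[Br-]
Why: Wittig methylenation of the aldehyde is far faster than any reaction at the hindered enoate and leaves the 6E alkene untouched.

**Step 3**
Reactants: 3 methyl (2E,6E)-3,7-dimethylnona-2,6,8-trienoate; 4 3-bromo-4-methylphenol
Product: 6 methyl (2E,6E)-9-(5-hydroxy-2-methylphenyl)-3,7-dimethylnona-2,6-dienoate, via alkylborane 5 (not isolated)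
Conditions: 9-borabicyclo[3.3.1]nonane (1.05 equiv), THF, 0 °C to rt; then 4, Pd(OAc)2 (3 mol %), 2-dicyclohexylphosphino-2′,6′-dimethoxybiphenyl (6 mol %), K3PO4 (3 equiv), H2O, 60 °C
Reagents that add atoms: none
Why: The borane hydroborates only the monosubstituted terminal alkene of the diene (anti-Markovnikov), and B-alkyl Suzuki–Miyaura coupling joins that sp3 carbon to the aryl bromide, the phenol being tolerated as its phenoxide.

**Step 4 (key step)**
Reactants: 6 methyl (2E,6E)-9-(5-hydroxy-2-methylphenyl)-3,7-dimethylnona-2,6-dienoate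
Product: 7 methyl (2E)-5-[(1R,8aS)-2,8a-dimethyl-6-oxo-1,4,6,8a-tetrahydronaphthalen-1-yl]-3-methylpent-2-enoate
Conditions: C2-symmetric 2,2′-{[2-(diacetoxy-λ3-iodanyl)-1,3-phenylene]bis(oxy)}bis[N-(2,4,6-trimethylphenyl)propanamide] (1.1 equiv, enantiomer chosen for the 1R,8aS dienone), (CF3)2CHOH/CH2Cl2 1:4, −40 °C
Reagents that add atoms: none
Why: Proposed new method: ligand exchange puts the phenol oxygen on trivalent iodine and makes the ring electrophilic at the methyl-bearing para carbon (phenoxenium-type umpolung), the tethered (E)-trisubstituted alkene attacks it through C-9 in a chair-like six-membered transition state (side chain equatorial and therefore cis to the new angular methyl, as in the ring-B closure of labdane biosynthesis), the tertiary C-8 cation loses H-7 (Zaitsev) to give the ring-B alkene, and the chiral lactamide arms are expected to shield one face of the iodine-bound arene so that C-10 and with it C-9 are set in the absolute sense; closest known reaction types are the PhI(OAc)2/(CF3)2CHOH oxidative dearomatisation–cation–olefin cyclisations of phenols and the enantioselective chiral aryl-iodine oxidative dearomatisations of 4-alkylphenols (spirolactonisation, para-quinol formation).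

**Step 5**
Reactants: 7 methyl (2E)-5-[(1R,8aS)-2,8a-dimethyl-6-oxo-1,4,6,8a-tetrahydronaphthalen-1-yl]-3-methylpent-2-enoate
Product: 8 methyl (2E)-5-[(1R,8aS)-2,8a-dimethyl-6-oxo-1,4,6,7,8,8a-hexahydronaphthalen-1-yl]-3-methylpent-2-enoate
Conditions: H2 (1 atm), RhCl(PPh3)3 (5 mol %), toluene/EtOH, rt
Reagents that add atoms: none
Why: Homogeneous hydrogenation saturates only the unhindered disubstituted C-1/C-2 alkene of the cross-conjugated dienone (as with steroidal 1,4-dien-3-ones) and leaves the trisubstituted alkenes and the enoate; no new stereocentre.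

**Step 6**
Reactants: 8 methyl (2E)-5-[(1R,8aS)-2,8a-dimethyl-6-oxo-1,4,6,7,8,8a-hexahydronaphthalen-1-yl]-3-methylpent-2-enoate
Product: 10 methyl (2E)-5-[(1R,4aS,5Z,8aS)-5-(hydroxymethylidene)-2,8a-dimethyl-6-oxo-1,4,4a,5,6,7,8,8a-octahydronaphthalen-1-yl]-3-methylpent-2-enoate, via lithium enolate 9 (not isolated)
Conditions: Li (2.2 equiv), NH3/THF, t-BuOH (1.0 equiv), −78 °C; NH3 removed; CF3CH2OCHO, THF, −78 to 0 °C; aq. NH4Cl
Reagents that add atoms: 2,2,2-trifluoroethyl formate, O=COCC(F)(F)F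
Why: Stork-type dissolving-metal reduction of the enone gives the regiospecific C-3/C-4 lithium enolate, axial protonation of the C-5 carbanion setting the trans ring fusion (H-5 anti to the angular methyl), and the enolate is C-formylated at C-4 by the activated formate (Claisen-type acylation).

**Step 7**
Reactants: 10 methyl (2E)-5-[(1R,4aS,5Z,8aS)-5-(hydroxymethylidene)-2,8a-dimethyl-6-oxo-1,4,4a,5,6,7,8,8a-octahydronaphthalen-1-yl]-3-methylpent-2-enoate
Product: 11 methyl (2E)-5-[(1R,4aS,5R,8aS)-5-formyl-2,5,8a-trimethyl-6-oxo-1,4,4a,5,6,7,8,8a-octahydronaphthalen-1-yl]-3-methylpent-2-enoate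
Conditions: MeI, K2CO3, acetone, 40 °C
Reagents that add atoms: iodomethane, CI
Why: C-alkylation of the hydroxymethylene-ketone enolate: iodomethane approaches C-4 from the face opposite the axial C-10 methyl, so the new methyl is equatorial and the formyl group ends axial and syn to the angular methyl, as in the methylation of 4-carboalkoxy-3-keto trans-decalins.

**Step 8**
Reactants: 11 methyl (2E)-5-[(1R,4aS,5R,8aS)-5-formyl-2,5,8a-trimethyl-6-oxo-1,4,4a,5,6,7,8,8a-octahydronaphthalen-1-yl]-3-methylpent-2-enoate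
Product: 14 methyl (2E)-5-[(1R,4aS,5R,7S,8aS)-7-(acetyloxy)-5-formyl-2,5,8a-trimethyl-6-oxo-1,4,4a,5,6,7,8,8a-octahydronaphthalen-1-yl]-3-methylpent-2-enoate, via potassium enolate 12 (not isolated), via potassium alkoxide 13 (not isolated)
Conditions: KN(SiMe3)2, THF, −78 °C; 2-(phenylsulfonyl)-3-phenyloxaziridine, −78 °C; Ac2O, −78 to 0 °C; aq. NH4Cl
Reagents that add atoms: 2-(phenylsulfonyl)-3-phenyloxaziridine, O=S(=O)(c1ccccc1)N1OC1c1ccccc1; acetic anhydride, CC(=O)OC(C)=O
Why: Only C-2 can be enolised, and Davis oxidation of the potassium enolate delivers oxygen from the face away from the two axial groups (C-10 methyl and C-4 formyl) to give the equatorial 2-oxygen, which is acetylated in the same pot.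

**Step 9**
Reactants: 14 methyl (2E)-5-[(1R,4aS,5R,7S,8aS)-7-(acetyloxy)-5-formyl-2,5,8a-trimethyl-6-oxo-1,4,4a,5,6,7,8,8a-octahydronaphthalen-1-yl]-3-methylpent-2-enoate
Product: 16 methyl (2E)-5-[(1R,4aS,5R,6R,7S,8aS)-7-(acetyloxy)-6-hydroxy-5-(hydroxymethyl)-2,5,8a-trimethyl-1,4,4a,5,6,7,8,8a-octahydronaphthalen-1-yl]-3-methylpent-2-enoate, via hydroxy ketone 15 (not isolated)
Conditions: Me4NBH(OAc)3 (5 equiv), MeCN/AcOH 1:1, −20 °C to rt
Reagents that add atoms: none
Why: The triacetoxyborohydride reduces the aldehyde first, and the resulting primary alkoxyborohydride delivers hydride intramolecularly to the C-3 ketone from the face of the axial CH2O group (Evans–Saksena hydroxyl-directed 1,3-anti reduction), giving the axial C-3 alcohol cis to the C-2 acetate.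

**Step 10**
Reactants: 16 methyl (2E)-5-[(1R,4aS,5R,6R,7S,8aS)-7-(acetyloxy)-6-hydroxy-5-(hydroxymethyl)-2,5,8a-trimethyl-1,4,4a,5,6,7,8,8a-octahydronaphthalen-1-yl]-3-methylpent-2-enoate
Product: 17 (2E)-5-[(1R,4aS,5R,6R,7S,8aS)-6,7-dihydroxy-5-(hydroxymethyl)-2,5,8a-trimethyl-1,4,4a,5,6,7,8,8a-octahydronaphthalen-1-yl]-3-methylpent-2-enoic acid
Conditions: LiOH, THF/MeOH/H2O 3:1:1, 40 °C; then 1 M HCl
Reagents that add atoms: lithium hydroxide, [Li+].[OH-]
Why: Saponification (BAc2) cleaves the methyl enoate and the secondary acetate in one operation; no stereocentre is touched because no carbonyl group flanks one at this stage.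

**Step 11**
Reactants: 17 (2E)-5-[(1R,4aS,5R,6R,7S,8aS)-6,7-dihydroxy-5-(hydroxymethyl)-2,5,8a-trimethyl-1,4,4a,5,6,7,8,8a-octahydronaphthalen-1-yl]-3-methylpent-2-enoic acid
Product: 18 (2E)-5-[(1R,4aS,5S,6R,7S,8aS)-5-formyl-6,7-dihydroxy-2,5,8a-trimethyl-1,4,4a,5,6,7,8,8a-octahydronaphthalen-1-yl]-3-methylpent-2-enoic acid
Conditions: 2,2,6,6-tetramethylpiperidin-1-oxyl (10 mol %), PhI(OAc)2 (1.1 equiv), CH2Cl2/MeCN, 0 °C to rt
Reagents that add atoms: none
Why: Oxoammonium (nitroxyl-catalysed) oxidation is selective for the primary alcohol over the two secondary ones and stops at the non-hydrated neopentyl aldehyde in dry solvent.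

**Step 12**
Reactants: 18 (2E)-5-[(1R,4aS,5S,6R,7S,8aS)-5-formyl-6,7-dihydroxy-2,5,8a-trimethyl-1,4,4a,5,6,7,8,8a-octahydronaphthalen-1-yl]-3-methylpent-2-enoic acid
Product: 20 (2E)-5-[(1R,4aS,5S,6R,7S,8aS)-6,7-bis(acetyloxy)-5-formyl-2,5,8a-trimethyl-1,4,4a,5,6,7,8,8a-octahydronaphthalen-1-yl]-3-methylpent-2-enoic acid, via mixed anhydride 19 (not isolated)
Conditions: Ac2O, pyridine, 4-(dimethylamino)pyridine (10 mol %), CH2Cl2, 0 °C to rt; then H2O/THF, dilute HCl
Reagents that add atoms: acetic anhydride, CC(=O)OC(C)=O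
Why: Nucleophile-catalysed (Steglich-type) acylation esterifies both secondary alcohols with retention, and the transient mixed anhydride of the acid is hydrolysed at its acetyl carbonyl during aqueous work-up.

**Compound list**
1 | methyl (2E)-3,7-dimethylocta-2,6-dienoate (methyl geranate) | CC(C)=CCC/C(C)=C/C(=O)OC | starting material
2 | methyl (2E,6E)-3,7-dimethyl-8-oxoocta-2,6-dienoate | O=C/C(C)=C/CC/C(C)=C/C(=O)OC | intermediate
3 | methyl (2E,6E)-3,7-dimethylnona-2,6,8-trienoate | C=C/C(C)=C/CC/C(C)=C/C(=O)OC | intermediate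
4 | 3-bromo-4-methylphenol | Cc1ccc(O)cc1Br | starting material
5 | methyl (2E,6E)-9-(9-borabicyclo[3.3.1]nonan-9-yl)-3,7-dimethylnona-2,6-dienoate | C1CC2CCCC(C1)B2CC/C(C)=C/CC/C(C)=C/C(=O)OC | intermediate
6 | methyl (2E,6E)-9-(5-hydroxy-2-methylphenyl)-3,7-dimethylnona-2,6-dienoate | Cc1ccc(O)cc1CC/C(C)=C/CC/C(C)=C/C(=O)OC | intermediate
7 | methyl (2E)-5-[(1R,8aS)-2,8a-dimethyl-6-oxo-1,4,6,8a-tetrahydronaphthalen-1-yl]-3-methylpent-2-enoate (side chain cis to the angular methyl) | O=C1C=C[C@@]2(C)[C@H](CC/C(C)=C/C(=O)OC)C(C)=CCC2=C1 | intermediate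
8 | methyl (2E)-5-[(1R,8aS)-2,8a-dimethyl-6-oxo-1,4,6,7,8,8a-hexahydronaphthalen-1-yl]-3-methylpent-2-enoate | O=C1CC[C@@]2(C)[C@H](CC/C(C)=C/C(=O)OC)C(C)=CCC2=C1 | intermediate
9 | lithium (4aR,5R,8aR)-5-[(3E)-5-methoxy-3-methyl-5-oxopent-3-en-1-yl]-4a,6-dimethyl-3,4,4a,5,8,8a-hexahydronaphthalen-2-olate (C-3/C-4 enolate, H-5 trans to the angular methyl) | C1C[C@@]2(C)[C@H](CC/C(C)=C/C(=O)OC)C(C)=CC[C@@H]2C=C1[O-].[Li+] | intermediate
10 | methyl (2E)-5-[(1R,4aS,5Z,8aS)-5-(hydroxymethylidene)-2,8a-dimethyl-6-oxo-1,4,4a,5,6,7,8,8a-octahydronaphthalen-1-yl]-3-methylpent-2-enoate | O=C1CC[C@@]2(C)[C@H](CC/C(C)=C/C(=O)OC)C(C)=CC[C@@H]2/C1=C/O | intermediate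
11 | methyl (2E)-5-[(1R,4aS,5R,8aS)-5-formyl-2,5,8a-trimethyl-6-oxo-1,4,4a,5,6,7,8,8a-octahydronaphthalen-1-yl]-3-methylpent-2-enoate (formyl axial, syn to the angular methyl) | O=C1CC[C@@]2(C)[C@H](CC/C(C)=C/C(=O)OC)C(C)=CC[C@@H]2[C@]1(C)C=O | intermediate
12 | potassium enolate of 11 (O–K on the C-3 oxygen, C-2=C-3 double bond, other centres as in 11) | [O-]C1=CC[C@@]2(C)[C@H](CC/C(C)=C/C(=O)OC)C(C)=CC[C@@H]2[C@]1(C)C=O.[K+] | intermediate
13 | potassium alkoxide of the 2-hydroxy derivative of 11 (O–K on C-2, equatorial, on the face opposite the angular methyl) | [O-][C@H]1C[C@@]2(C)[C@H](CC/C(C)=C/C(=O)OC)C(C)=CC[C@@H]2[C@](C)(C=O)C1=O.[K+] | intermediate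
14 | methyl (2E)-5-[(1R,4aS,5R,7S,8aS)-7-(acetyloxy)-5-formyl-2,5,8a-trimethyl-6-oxo-1,4,4a,5,6,7,8,8a-octahydronaphthalen-1-yl]-3-methylpent-2-enoate | CC(=O)O[C@H]1C[C@@]2(C)[C@H](CC/C(C)=C/C(=O)OC)C(C)=CC[C@@H]2[C@](C)(C=O)C1=O | intermediate
15 | methyl (2E)-5-[(1R,4aS,5R,7S,8aS)-7-(acetyloxy)-5-(hydroxymethyl)-2,5,8a-trimethyl-6-oxo-1,4,4a,5,6,7,8,8a-octahydronaphthalen-1-yl]-3-methylpent-2-enoate | CC(=O)O[C@H]1C[C@@]2(C)[C@H](CC/C(C)=C/C(=O)OC)C(C)=CC[C@@H]2[C@](C)(CO)C1=O | intermediate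
16 | methyl (2E)-5-[(1R,4aS,5R,6R,7S,8aS)-7-(acetyloxy)-6-hydroxy-5-(hydroxymethyl)-2,5,8a-trimethyl-1,4,4a,5,6,7,8,8a-octahydronaphthalen-1-yl]-3-methylpent-2-enoate | CC(=O)O[C@H]1C[C@@]2(C)[C@H](CC/C(C)=C/C(=O)OC)C(C)=CC[C@@H]2[C@](C)(CO)[C@H]1O | intermediate
17 | (2E)-5-[(1R,4aS,5R,6R,7S,8aS)-6,7-dihydroxy-5-(hydroxymethyl)-2,5,8a-trimethyl-1,4,4a,5,6,7,8,8a-octahydronaphthalen-1-yl]-3-methylpent-2-enoic acid | O[C@H]1C[C@@]2(C)[C@H](CC/C(C)=C/C(=O)O)C(C)=CC[C@@H]2[C@](C)(CO)[C@H]1O | intermediate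
18 | (2E)-5-[(1R,4aS,5S,6R,7S,8aS)-5-formyl-6,7-dihydroxy-2,5,8a-trimethyl-1,4,4a,5,6,7,8,8a-octahydronaphthalen-1-yl]-3-methylpent-2-enoic acid | O[C@H]1C[C@@]2(C)[C@H](CC/C(C)=C/C(=O)O)C(C)=CC[C@@H]2[C@](C)(C=O)[C@H]1O | intermediate
19 | mixed carboxylic–acetic anhydride of 20 (side chain ends in C(=O)–O–C(=O)CH3, ring centres as in 20) | CC(=O)O[C@H]1C[C@@]2(C)[C@H](CC/C(C)=C/C(=O)OC(C)=O)C(C)=CC[C@@H]2[C@](C)(C=O)[C@H]1OC(C)=O | intermediate
20 | (2E)-5-[(1R,4aS,5S,6R,7S,8aS)-6,7-bis(acetyloxy)-5-formyl-2,5,8a-trimethyl-1,4,4a,5,6,7,8,8a-octahydronaphthalen-1-yl]-3-methylpent-2-enoic acid (CNP0273594.1) | CC(=O)O[C@H]1C[C@@]2(C)[C@H](CC/C(C)=C/C(=O)O)C(C)=CC[C@@H]2[C@](C)(C=O)[C@H]1OC(C)=O | target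

**Totals**
Total step count: 12. Longest linear sequence: 12 steps (1 to 20); 4 is bought and enters at step 3.

**Steps most likely to fail**

Step 4. The ring closure itself has close racemic precedent, but control of the absolute configuration by a chiral iodane at the para carbon with a carbon nucleophile is untested. The C-8 cation may also lose a proton to the exocyclic or tetrasubstituted alkene, or be captured by the enoate. Fallback: give up reagent control and resolve. Setting out from 6, PhI(OAc)2 in (CF3)2CHOH at −20 °C gives the racemic dienone, that is 7 together with its mirror image methyl (2E)-5-[(1S,8aR)-2,8a-dimethyl-6-oxo-1,4,6,8a-tetrahydronaphthalen-1-yl]-3-methylpent-2-enoate F1. The two are separated by preparative chromatography on an amylose tris(3,5-dimethylphenylcarbamate) phase, and the route is re-entered at 7.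

Step 6. The side-chain enoate is itself reducible by lithium in ammonia, so the chemoselectivity rests on limiting lithium and on the lower reduction potential of the enone. Fallback: mask the enoate as a carboxylate for the reduction. Setting out from 8, the methyl ester is cleaved with Me3SnOH in 1,2-dichloroethane to (2E)-5-[(1R,8aS)-2,8a-dimethyl-6-oxo-1,4,6,7,8,8a-hexahydronaphthalen-1-yl]-3-methylpent-2-enoic acid F2. Deprotonation with LiN(SiMe3)2 and reduction with Li/NH3 as in step 6 give the dilithium enolate carboxylate F3, whose conjugated carboxylate resists further reduction. Formylation with trifluoroethyl formate gives (2E)-5-[(1R,4aS,5Z,8aS)-5-(hydroxymethylidene)-2,8a-dimethyl-6-oxo-1,4,4a,5,6,7,8,8a-octahydronaphthalen-1-yl]-3-methylpent-2-enoic acid F4. Excess MeI/K2CO3 then methylates C-4 and the carboxylate in one operation, which comes back to the route at 11.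

Step 11. The primary alcohol is neopentyl and axial, so its rate advantage over the unhindered equatorial C-2 alcohol may be small, and PhI(OAc)2 can cleave cis-1,2-diols. Fallback: oxidise before the diol is unmasked and cleave the ester last without hydroxide. Setting out from 16, the same nitroxyl/PhI(OAc)2 oxidation gives methyl (2E)-5-[(1R,4aS,5S,6R,7S,8aS)-7-(acetyloxy)-5-formyl-6-hydroxy-2,5,8a-trimethyl-1,4,4a,5,6,7,8,8a-octahydronaphthalen-1-yl]-3-methylpent-2-enoate F5. Acetylation (Ac2O, pyridine, 4-(dimethylamino)pyridine) gives methyl (2E)-5-[(1R,4aS,5S,6R,7S,8aS)-6,7-bis(acetyloxy)-5-formyl-2,5,8a-trimethyl-1,4,4a,5,6,7,8,8a-octahydronaphthalen-1-yl]-3-methylpent-2-enoate F6. The methyl ester is then removed by SN2 demethylation with LiI in refluxing ethyl acetate, which leaves the acetates and the aldehyde alone and comes back to the route at 20.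

**Further compounds**
F1 | step 4 | methyl (2E)-5-[(1S,8aR)-2,8a-dimethyl-6-oxo-1,4,6,8a-tetrahydronaphthalen-1-yl]-3-methylpent-2-enoate | O=C1C=C[C@]2(C)[C@@H](CC/C(C)=C/C(=O)OC)C(C)=CCC2=C1
F2 | step 6 | (2E)-5-[(1R,8aS)-2,8a-dimethyl-6-oxo-1,4,6,7,8,8a-hexahydronaphthalen-1-yl]-3-methylpent-2-enoic acid | O=C1CC[C@@]2(C)[C@H](CC/C(C)=C/C(=O)O)C(C)=CCC2=C1
F3 | step 6 | dilithium enolate carboxylate from 1,4-reduction of F2 (lithium carboxylate, lithium C-3/C-4 enolate, H-5 trans to the angular methyl) | C1C[C@@]2(C)[C@H](CC/C(C)=C/C(=O)[O-])C(C)=CC[C@@H]2C=C1[O-].[Li+].[Li+]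
F4 | step 6 | (2E)-5-[(1R,4aS,5Z,8aS)-5-(hydroxymethylidene)-2,8a-dimethyl-6-oxo-1,4,4a,5,6,7,8,8a-octahydronaphthalen-1-yl]-3-methylpent-2-enoic acid | O=C1CC[C@@]2(C)[C@H](CC/C(C)=C/C(=O)O)C(C)=CC[C@@H]2/C1=C/O
F5 | step 11 | methyl (2E)-5-[(1R,4aS,5S,6R,7S,8aS)-7-(acetyloxy)-5-formyl-6-hydroxy-2,5,8a-trimethyl-1,4,4a,5,6,7,8,8a-octahydronaphthalen-1-yl]-3-methylpent-2-enoate | CC(=O)O[C@H]1C[C@@]2(C)[C@H](CC/C(C)=C/C(=O)OC)C(C)=CC[C@@H]2[C@](C)(C=O)[C@H]1O
F6 | step 11 | methyl (2E)-5-[(1R,4aS,5S,6R,7S,8aS)-6,7-bis(acetyloxy)-5-formyl-2,5,8a-trimethyl-1,4,4a,5,6,7,8,8a-octahydronaphthalen-1-yl]-3-methylpent-2-enoate | CC(=O)O[C@H]1C[C@@]2(C)[C@H](CC/C(C)=C/C(=O)OC)C(C)=CC[C@@H]2[C@](C)(C=O)[C@H]1OC(C)=O
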